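**Plan**
- Retrosynthesis: the 4'-O–Si and 7-O–prenyl bonds are cut first. Ring A is then opened at C5–C6 (Claisen), the acetyl unit is removed at C7–C8, ring C is opened at O1–C8a, and the chain is cut at C4a–C8a and C2–C3.
- Forward: ring B is bought as methyl vanillate. C2–C3 and then C4a–C8a are joined on methyl 4-methoxyacetoacetate, ring C (a 4-pyranone) closes by cyclodehydration, C7–C8 is added at the methoxymethyl group, and ring A closes last. 7-O-Prenylation and desilylation finish the route.
- Enabling feature: ring A is a resorcinol (oxygen on C5 and C7, hydrogen on C6), the pattern of a folded 1,3-dicarbonyl chain. Folding it onto a finished ring C whose O1 already sits on C8a fixes the methoxy group at C8.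
- Stereochemistry: the target is achiral. The only sp3 centres occur in racemic, enolisable intermediates and vanish on pyranone formation and aromatisation.

Key step: step 5

Assumption: the amide bases and Bu4NF are used as commercial solutions, and enolisable polycarbonyl intermediates are named and drawn in their keto forms as racemates. Ar stands for the 3-methoxy-4-[(triisopropylsilyl)oxy]phenyl group.

Step 1
Reactants: 1 methyl vanillate (methyl 4-hydroxy-3-methoxybenzoate)
Product: 2 methyl 3-methoxy-4-[(triisopropylsilyl)oxy]benzoate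
Conditions: TIPSCl (1.2 equiv), imidazole (2.5 equiv), DMF, rt
Reagents that add atoms: chlorotri(propan-2-yl)silane (TIPSCl), CC(C)[Si](Cl)(C(C)C)C(C)C
Why: Silyl ether formation on a phenol; the bulky triisopropylsilyl ether should survive amide bases and CF3CO2H and is later removed by fluoride without harm to an allylic ether.

Step 2
Reactants: 2 methyl 3-methoxy-4-[(triisopropylsilyl)oxy]benzoate; 3 methyl 4-methoxyacetoacetate (methyl 4-methoxy-3-oxobutanoate)
Product: 4 methyl 4-methoxy-5-Ar-3,5-dioxopentanoate (racemic at C4)
Conditions: 3 (2.3 equiv), LiN(i-Pr)2 (4.6 equiv), THF, −78 to 0 °C; then 2 (1 equiv), −78 to 0 °C; aq. HCl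
Reagents that add atoms: none
Why: γ-Acylation of a β-keto ester dianion by an ester (Claisen-type condensation), in which the more basic C4 carbanion attacks the benzoate, the excess dianion takes up the acidic proton of the diketo ester formed, and the methoxy group on C4 becomes the future 3-methoxy group.

Step 3
Reactants: 4 methyl 4-methoxy-5-Ar-3,5-dioxopentanoate; 5 methoxyacetyl chloride
Product: 7 methyl 6-Ar-5-methoxy-2-(methoxymethyl)-4-oxo-4H-pyran-3-carboxylate, via triketo ester 6 (not isolated)
Conditions: MgCl2 (1.1 equiv), pyridine (2.2 equiv), CH2Cl2, 0 °C; 5 (1.1 equiv), 0 °C to rt; 1 M HCl wash; then CF3CO2H, CH2Cl2, rt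
Reagents that add atoms: none
Why: Magnesium-chelate (soft-enolisation) C-acylation at C2 of the β-keto ester, the only site whose product is held as a stable tricarbonyl chelate, followed by acid-catalysed cyclodehydration of the 1,3,5-triketone to the 4-pyranone, in which the two outer ketones condense and the less electrophilic ester is left as the 3-carboxylate.

Step 4
Reactants: 7 methyl 6-Ar-5-methoxy-2-(methoxymethyl)-4-oxo-4H-pyran-3-carboxylate; 8 N-methoxy-N-methylacetamide
Product: 9 methyl 6-Ar-5-methoxy-2-(1-methoxy-2-oxopropyl)-4-oxo-4H-pyran-3-carboxylate (racemic)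
Conditions: LiN(SiMe3)2 (2.2 equiv), THF, −78 °C; 8 (1.2 equiv), −78 to 0 °C; AcOH quench at −78 °C
Reagents that add atoms: none
Why: Vinylogous (lateral) deprotonation of the 2-alkyl group of a 4-pyranone and Claisen-type C-acylation of the extended enolate by a Weinreb amide, which transfers one acetyl group only, while the silylamide is too weak to deprotonate the new acetyl methyl, so the product should stay as its C8 enolate until the quench.

Step 5
Reactants: 9 methyl 6-Ar-5-methoxy-2-(1-methoxy-2-oxopropyl)-4-oxo-4H-pyran-3-carboxylate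
Product: 10 2-Ar-5,7-dihydroxy-3,8-dimethoxy-4H-chromen-4-one
Conditions: LiN(i-Pr)2 (3.5 equiv), THF, −78 to 0 °C; cold aq. HCl
Reagents that add atoms: none
Why: Intramolecular Claisen (Dieckmann-type) condensation with aromatisation: the first equivalent of LiN(i-Pr)2 removes the acidic C8–H, the second deprotonates the acetyl methyl, this terminal carbanion (C6) adds to the ester carbonyl (C5), methoxide leaves, and the cyclic 1,3-dione loses a C6 proton to give the resorcinol bis-phenoxide. The closest known reaction is the base-induced cyclisation of ortho-(2-oxopropyl)benzoates to naphthalene-1,3-diols and, more broadly, the folding of polycarbonyl dianions to resorcinols. Ring A closes in a 6-exo-trig mode onto the ester on the neighbouring ring carbon. No stereocentre is created, and the racemic C8 centre of 9 becomes sp2. The step needs attack by carbon on the ester and not attack by the enolate oxygen (enol lactone) or addition to the C4 ring carbonyl: full dianion formation by the strong amide base makes C6 the most nucleophilic site, an enol lactone would be reopened by the lithium methoxide set free, the tethered carbanion cannot reach the π-face of C4 from within the ring plane, and only the C5–C6 closure is made irreversible by aromatisation. Because O1 is already bonded to C8a, the methoxy group can only end up on C8.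

Step 6
Reactants: 10 2-Ar-5,7-dihydroxy-3,8-dimethoxy-4H-chromen-4-one; 11 prenyl bromide (1-bromo-3-methylbut-2-ene)
Product: 12 2-Ar-5-hydroxy-3,8-dimethoxy-7-[(3-methylbut-2-en-1-yl)oxy]-4H-chromen-4-one
Conditions: 11 (1.1 equiv), K2CO3 (1.2 equiv), acetone, rt
Reagents that add atoms: none
Why: Williamson ether synthesis at the 7-hydroxyl, the most acidic free phenol (para to the C4 carbonyl), while the 5-hydroxyl is held in a hydrogen bond to C4=O and the 4'-oxygen is still silylated, so one equivalent of mild base in an aprotic solvent should alkylate O7 only.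

Step 7
Reactants: 12 2-Ar-5-hydroxy-3,8-dimethoxy-7-[(3-methylbut-2-en-1-yl)oxy]-4H-chromen-4-one
Product: 13 5,4'-dihydroxy-3,8,3'-trimethoxy-7-prenyloxyflavone (target)
Conditions: Bu4NF (1.1 equiv), AcOH (1.1 equiv), THF, 0 °C
Reagents that add atoms: none
Why: Fluoride-induced cleavage of the aryl silyl ether (desilylation), buffered with acetic acid so that the prenyl ether, the chelated 5-hydroxyl and the flavone core should remain untouched.

**Compound list**
1 | methyl vanillate (methyl 4-hydroxy-3-methoxybenzoate) | COC(=O)c1ccc(O)c(OC)c1 | starting material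
2 | methyl 3-methoxy-4-[(triisopropylsilyl)oxy]benzoate | COC(=O)c1ccc(O[Si](C(C)C)(C(C)C)C(C)C)c(OC)c1 | intermediate
3 | methyl 4-methoxyacetoacetate (methyl 4-methoxy-3-oxobutanoate) | COCC(=O)CC(=O)OC | starting material
4 | methyl 4-methoxy-5-{3-methoxy-4-[(triisopropylsilyl)oxy]phenyl}-3,5-dioxopentanoate (racemic) | COC(=O)CC(=O)C(OC)C(=O)c1ccc(O[Si](C(C)C)(C(C)C)C(C)C)c(OC)c1 | intermediate
5 | methoxyacetyl chloride | COCC(=O)Cl | starting material
6 | methyl 4-methoxy-2-(methoxyacetyl)-5-{3-methoxy-4-[(triisopropylsilyl)oxy]phenyl}-3,5-dioxopentanoate (triketo ester, mixture of stereoisomers and enols, not isolated) | COCC(=O)C(C(=O)OC)C(=O)C(OC)C(=O)c1ccc(O[Si](C(C)C)(C(C)C)C(C)C)c(OC)c1 | intermediate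
7 | methyl 5-methoxy-2-(methoxymethyl)-6-{3-methoxy-4-[(triisopropylsilyl)oxy]phenyl}-4-oxo-4H-pyran-3-carboxylate | COCc1oc(-c2ccc(O[Si](C(C)C)(C(C)C)C(C)C)c(OC)c2)c(OC)c(=O)c1C(=O)OC | intermediate
8 | N-methoxy-N-methylacetamide | CC(=O)N(C)OC | starting material
9 | methyl 5-methoxy-2-(1-methoxy-2-oxopropyl)-6-{3-methoxy-4-[(triisopropylsilyl)oxy]phenyl}-4-oxo-4H-pyran-3-carboxylate (racemic) | COC(=O)c1c(C(OC)C(C)=O)oc(-c2ccc(O[Si](C(C)C)(C(C)C)C(C)C)c(OC)c2)c(OC)c1=O | intermediate
10 | 5,7-dihydroxy-3,8-dimethoxy-2-{3-methoxy-4-[(triisopropylsilyl)oxy]phenyl}-4H-chromen-4-one | COc1c(-c2ccc(O[Si](C(C)C)(C(C)C)C(C)C)c(OC)c2)oc2c(OC)c(O)cc(O)c2c1=O | intermediate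
11 | prenyl bromide (1-bromo-3-methylbut-2-ene) | CC(C)=CCBr | starting material
12 | 5-hydroxy-3,8-dimethoxy-2-{3-methoxy-4-[(triisopropylsilyl)oxy]phenyl}-7-[(3-methylbut-2-en-1-yl)oxy]-4H-chromen-4-one | COc1c(-c2ccc(O[Si](C(C)C)(C(C)C)C(C)C)c(OC)c2)oc2c(OC)c(OCC=C(C)C)cc(O)c2c1=O | intermediate
13 | 5,4'-dihydroxy-3,8,3'-trimethoxy-7-prenyloxyflavone | COc1cc(-c2oc3c(OC)c(OCC=C(C)C)cc(O)c3c(=O)c2OC)ccc1O | target

**Totals**
Total step count: 7. Longest linear sequence: 7 steps (1 → 2 → 4 → 7 → 9 → 10 → 12 → 13).

**Steps most likely to fail**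

Step 5 (key step). The second deprotonation at C6 may stay incomplete because the C8 enolate is strongly stabilised. The mono-enolate could then close through oxygen onto the ester, or the pyranone could be degraded by the excess base. The fallback gives the nucleophilic carbon a removable anion-stabilising group. It sets out from 7: the lateral enolate (LiN(SiMe3)2, THF, −78 °C) is acylated with N-methoxy-N-methyl-2-(phenylsulfanyl)acetamide to methyl 5-methoxy-2-[1-methoxy-2-oxo-3-(phenylsulfanyl)propyl]-6-{3-methoxy-4-[(triisopropylsilyl)oxy]phenyl}-4-oxo-4H-pyran-3-carboxylate F1. The sulfur-stabilised C6 carbanion of F1 should form with LiN(SiMe3)2 alone and close by the same Claisen condensation to 5,7-dihydroxy-3,8-dimethoxy-2-{3-methoxy-4-[(triisopropylsilyl)oxy]phenyl}-6-(phenylsulfanyl)-4H-chromen-4-one F2. Raney Ni in ethanol should then remove the sulfur substituent, and the route is rejoined at 10.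

Step 3. Acylation may occur at the wrong enolate (on oxygen or through C4 of the slightly more acidic 2-methoxy-1,3-diketone unit) and give mixtures. The fallback reverses the order of the two acylations so that symmetry removes the question. It sets out from 3: C-acylation with 5 (MgCl2, pyridine, CH2Cl2) should give methyl 4-methoxy-2-(methoxyacetyl)-3-oxobutanoate F3, whose two methoxyacetyl arms are equivalent. Its dianion (LiN(i-Pr)2, 2 equiv per F3, F3 in excess, THF, −78 to 0 °C) is acylated by ester 2 at either methoxymethyl carbon. This comes back to the route at triketo ester 6, which is closed with CF3CO2H to 7 as before.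

Step 4. The stabilised extended enolate may react sluggishly with the amide, or be acylated on oxygen or at the ring carbon that carries the ester. The fallback replaces acylation by aldol addition and oxidation. It sets out from 7: the lateral enolate (LiN(SiMe3)2, THF, −78 °C) is added to acetaldehyde and quenched cold to methyl 2-(2-hydroxy-1-methoxypropyl)-5-methoxy-6-{3-methoxy-4-[(triisopropylsilyl)oxy]phenyl}-4-oxo-4H-pyran-3-carboxylate F4 (mixture of diastereomers). Dess–Martin periodinane oxidation of F4 in CH2Cl2 comes back to the route at 9.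

**Further compounds**
F1 | step 5 | methyl 5-methoxy-2-[1-methoxy-2-oxo-3-(phenylsulfanyl)propyl]-6-{3-methoxy-4-[(triisopropylsilyl)oxy]phenyl}-4-oxo-4H-pyran-3-carboxylate (racemic) | COC(=O)c1c(C(OC)C(=O)CSc2ccccc2)oc(-c2ccc(O[Si](C(C)C)(C(C)C)C(C)C)c(OC)c2)c(OC)c1=O
F2 | step 5 | 5,7-dihydroxy-3,8-dimethoxy-2-{3-methoxy-4-[(triisopropylsilyl)oxy]phenyl}-6-(phenylsulfanyl)-4H-chromen-4-one | COc1c(-c2ccc(O[Si](C(C)C)(C(C)C)C(C)C)c(OC)c2)oc2c(OC)c(O)c(Sc3ccccc3)c(O)c2c1=O
F3 | step 3 | methyl 4-methoxy-2-(methoxyacetyl)-3-oxobutanoate | COCC(=O)C(C(=O)OC)C(=O)COC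
F4 | step 4 | methyl 2-(2-hydroxy-1-methoxypropyl)-5-methoxy-6-{3-methoxy-4-[(triisopropylsilyl)oxy]phenyl}-4-oxo-4H-pyran-3-carboxylate (mixture of diastereomers) | COC(=O)c1c(C(OC)C(C)O)oc(-c2ccc(O[Si](C(C)C)(C(C)C)C(C)C)c(OC)c2)c(OC)c1=O
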